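**Counted catalyst.** The catalyst charged stays a fixed amount however it is shared among its forms, so I keep count of the part still able to turn over, the charged [free catalyst] minus the charged [impurity], 0.380 mM in the flask: this is the working catalyst.

| setting | cedar | alder | ash | flask |
|---|---|---|---|---|
| starting material | 0.10 M | 0.10 M | 0.10 M | 0.10 M |
| free catalyst | 0.70 mM | 1.1 mM | 0.50 mM | 0.50 mM |
| impurity | 0.12 mM | 0.12 mM | 0.18 mM | 0.12 mM |
| remark | run made earlier | run made earlier | run made earlier |  |

| run | time / min | target / % | starting material / % |
|---|---|---|---|
| cedar | 2.00 | 7.7 | 91.9 |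
| cedar | 6.00 | 22.2 | 76.0 |
| cedar | 10.0 | 36.9 | 62.5 |
| cedar | 15.0 | 52.0 | 46.6 |
| cedar | 20.0 | 66.9 | 32.1 |
| cedar | 30.0 | 88.1 | 11.4 |
| cedar | 40.0 | 97.6 | 3.3 |
| alder | 3.00 | 18.7 | 81.4 |
| alder | 4.00 | 24.7 | 74.1 |
| alder | 6.00 | 37.0 | 62.5 |
| alder | 10.0 | 57.9 | 40.3 |
| alder | 15.0 | 80.1 | 19.9 |
| alder | 25.0 | 97.4 | 1.6 |
| alder | 40.0 | 98.6 | 0.4 |
| ash | 3.00 | 6.3 | 93.2 |
| ash | 10.0 | 21.5 | 79.3 |
| ash | 15.0 | 30.8 | 69.3 |
| ash | 25.0 | 49.0 | 49.9 |
| ash | 40.0 | 72.8 | 26.8 |

(readings scatter by 0.5 percentage points)

1. apparent order in free catalyst when 20% of the starting material are converted (percent change of the rate of making target for one percent more free catalyst charged)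
2. factor on the rate of making target when 20% of the starting material are converted if free catalyst is charged twice over



**Main step.** With just the main step, the rate of making target follows the charged catalyst, which gives an order of 1 and a factor of 2 on doubling.

**Adding impurity.** If each impurity takes one catalyst away, what is lost is a fixed amount rather than a fixed share, so in the flask the order becomes the charge over the working catalyst, 1.32, and doubling gives 2.32. This is stoichiometric poisoning by titration, and I take it as finished early, since cedar's target reads 7.7% at 2.00 min and 36.9% at 10.0 min, close to a straight line from zero.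

**The rest.** Cedar, alder, ash and the flask each start from 0.10 M of starting material, so at one conversion [starting material] and [target] match between them, and if the rate is the working catalyst times some function of those two, that function cancels in a ratio of rates. Integrated, this says that the times to one reading should stand inversely as the working catalyst. Cedar and alder both read 62.5% of starting material, at 10.0 min and 6.00 min, a ratio of 1.67; working catalyst gives 1.69, charged catalyst 1.57.

**Second flask.** Cedar reads 46.6% at 15.0 min, so ash, with less working catalyst than cedar, should reach that reading at 27.2 min. A straight line between ash's readings gives 46.5% there.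

**The forecast.** It gives 1.32 and 2.32, on the ground that “So the impurity titrates catalyst 1:1.”

**The result.** The flask gives an order of 1.3 and a factor of 2.32.

    catalyst intermediate B ⇌ free catalyst + target (K = 1.60 M, k = 14.0 min⁻¹)
    free catalyst + impurity → spent catalyst (k = 34000 M⁻¹ min⁻¹)
    starting material + free catalyst → catalyst intermediate A (k = 320 M⁻¹ min⁻¹)
    catalyst intermediate A → catalyst intermediate B (k = 21.0 min⁻¹)

**Impurity's clock.** With free catalyst as it stands in the flask at 3.00 min, the impurity has a half-life of 0.242 min, far shorter than the 7.96 min at which 20% of the starting material is converted, and 0.0159% of its charge stands at 3.00 min. At 15.0 min spent catalyst holds 24.0% of the catalyst charged, while catalyst intermediate A, catalyst intermediate B and free catalyst together hold 76.0%, against the working catalyst's 0.380 mM of 0.50 mM, which is 76.0%.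

The runs stem from a simulated flask on assumed constants; noise was put on by code.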